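**Retrosynthetic overview**
1. 18 ⇐ 17 (ketal hydrogenolysis) ⇐ 12: C1–H is delivered from Si–H tethers on the cis C2/C3 CH2O arms to the C1 diarylcarbenium ion, so the aryl group ends trans to both arms.
2. 12 ⇐ lactone 11 (LiAlH4) ⇐ photoenolisation/Diels–Alder of 2-methylbenzophenone 6 with (5S)-menthyloxybutenolide 9: forms C1–C2 and C3–C4, closes ring B, sets C2/C3 (cis) and the C1 carbinol.
3. Hooks in the target: C4 is a bare benzylic CH2 on ring A (former ortho-CH3), C1 carries both aryl rings (former C=O), C2/C3 carry cis CH2OH groups (former cyclic cis-dienophile), and the C7/C8 catechol flanks C8a (the two methyl ethers a C1 ketone lets BCl3 remove).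
4. 6 ⇐ 4 ⇐ 3 ⇐ Friedel–Crafts acylation of mirror-symmetric 3,4,5-trimethoxytoluene 1 with 3,4,5-trimethoxybenzoyl chloride 2 (regiochemistry fixed by symmetry).
5. Ring order: ring A and the pendant aryl ring are bought; ring B is the only ring built (step 5).

Key step: step 5

Remark: tetralin numbering is used throughout (C1 diaryl carbon, C2/C3 CH2OH carbons, C4 CH2, C5–C8 ring A); in it the target is (1S,2R,3S), i.e. the C1 aryl group is trans to the two mutually cis hydroxymethyl groups.

**Step 1**
Reactants: 1 3,4,5-trimethoxytoluene; 2 3,4,5-trimethoxybenzoyl chloride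
Product: 3 (2,3,4-trimethoxy-6-methylphenyl)(3,4,5-trimethoxyphenyl)methanone
Conditions: AlCl3 (1.1 equiv), CH2Cl2, 0 °C; cold 1 M HCl
Reagents that add atoms: 3,4,5-trimethoxybenzoyl chloride (2), COc1cc(cc(OC)c1OC)C(Cl)=O
Why: Friedel–Crafts acylation of a strongly activated arene whose two free positions are equivalent by symmetry, so only one regioisomer can form.

**Step 2**
Reactants: 3
Product: 4 (2,3-dihydroxy-4-methoxy-6-methylphenyl)(3,4,5-trimethoxyphenyl)methanone
Conditions: BCl3 (2.5 equiv), CH2Cl2, −78 → 20 °C; H2O/MeOH
Reagents that add atoms: none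
Why: Chelation-directed Lewis-acid ether cleavage, in which boron bound to the ketone oxygen cleaves the ortho methyl ether and the resulting aryloxyboron chloride cleaves the neighbouring one through a five-membered catechol borate, as known for 2,3,4-trimethoxyaryl carbonyl compounds; the four non-chelated methyl ethers should survive.

**Step 3**
Reactants: 4; 5 dichlorodiphenylmethane
Product: 6 (7-methoxy-5-methyl-2,2-diphenyl-1,3-benzodioxol-4-yl)(3,4,5-trimethoxyphenyl)methanone
Conditions: Ph2CCl2 (1.3 equiv), Ph2O, 175 °C
Reagents that add atoms: dichlorodiphenylmethane (5), ClC(Cl)(c1ccccc1)c1ccccc1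
Why: Ketalisation of a catechol with a gem-dichloride, which removes the phenolic O–H that would quench the excited ketone by proton transfer and installs a group with no abstractable hydrogen.

**Step 4**
Reactants: 7 5-hydroxy-2(5H)-furanone; 8 (+)-menthol, (1S,2R,5S)
Product: 9 (5S)-5-[(1S,2R,5S)-menthyloxy]-2(5H)-furanone
Conditions: p-TsOH (cat.), toluene, reflux (Dean–Stark); crystallisation from petroleum ether, mother liquor re-equilibrated (p-TsOH) and recrystallised
Reagents that add atoms: (+)-menthol (8), C[C@H]1CC[C@@H]([C@H](C1)O)C(C)C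
Why: Acid-catalysed acetalisation of the cyclic hemiacetal, in which the C5 epimers interconvert under acid and the (5S) epimer is expected to crystallise, being the mirror image of the crystalline (5R) acetal formed from (−)-menthol (crystallisation-driven diastereomer enrichment).

**Step 5**
Reactants: 6; 9
Product: 11 cis-fused hydroxy lactone adduct (tetralin numbering 1R,2S,3S; lactone C=O on C2; acetal carbon S on C3), via photodienol 10 (not isolated)
Conditions: hν (365 nm LEDs), 9 (3 equiv), degassed toluene (0.02 M in 6), 20 °C, Ar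
Reagents that add atoms: butenolide 9, C[C@H]1CC[C@@H]([C@H](C1)O[C@@H]1C=CC(=O)O1)C(C)C
Why: n→π* excitation of 6 and intersystem crossing give a triplet ketone that abstracts hydrogen from the ortho-methyl group (1,5-HAT), and the biradical relaxes to hydroxy-o-quinodimethane 10, whose long-lived isomer (OH turned toward the dioxole oxygen, aryl turned inward) is trapped in a thermal [4+2] addition driven by re-aromatisation of ring A. The closest known reaction type is the photoenolisation/Diels–Alder trapping of 2-methylbenzophenone photoenols by cyclic cis-dienophiles such as maleic anhydride and maleimides, combined with the anti-selective Diels–Alder chemistry of 5-alkoxy-2(5H)-furanones. Ring B is closed by an intermolecular suprafacial–suprafacial [4+2] addition that forms C3–C4 (CH2 terminus to the butenolide β-carbon, the leading bond) and C1–C2 (carbinol terminus to the α-carbon) in one operation. C2 and C3 are set as a cis pair by the Z-alkene locked in the butenolide ring and in the absolute sense by attack on the face opposite the menthyloxy group of the (5S)-acetal, while C1 is set by the endo rule (outward OH cis to, and hydrogen-bonded with, the lactone carbonyl). The step needs hydrogen abstraction from the methyl group only (secured by a ketal without abstractable hydrogen and the absence of a phenolic O–H), the "ortho" regiochemistry (secured by the donor OH on C1, which puts the largest HOMO coefficient on the CH2 terminus, against the largest LUMO coefficient on the β-carbon) and face selectivity (secured by the acetal substituent). The endo/exo outcome is not critical, because the C1 carbinol centre is re-set in step 8, and the adduct no longer absorbs at 365 nm.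

**Step 6**
Reactants: 11
Product: 12 (1R,2R,3S)-1-hydroxy-2,3-bis(hydroxymethyl)-6-methoxy-7,8-(diphenylmethylenedioxy)-1-(3,4,5-trimethoxyphenyl)tetralin
Conditions: LiAlH4 (3 equiv), THF, −20 → 0 °C; Rochelle salt
Reagents that add atoms: none
Why: Hydride reduction of the lactone carbonyl and of the acetal carbon (which collapses to an aldehyde with loss of menthoxide) gives both CH2OH groups without touching a stereocentre, the low temperature guarding against retro-aldol opening of the β-hydroxy lactone.

**Step 7**
Reactants: 12; 13 di-tert-butylchlorosilane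
Product: 14 bis(di-tert-butylsilyl) ether of 12 at the two primary hydroxyl groups
Conditions: t-Bu2SiHCl (2.4 equiv), imidazole (5 equiv), DMF, 0 °C → rt
Reagents that add atoms: di-tert-butylchlorosilane (13), CC(C)(C)[SiH](Cl)C(C)(C)C
Why: Silyl ether formation with a chlorosilane and imidazole is selective for the two primary alcohols, the tertiary diaryl carbinol being too hindered to react.

**Step 8**
Reactants: 14
Product: 17 (1S,2R,3S)-2,3-bis(hydroxymethyl)-6-methoxy-7,8-(diphenylmethylenedioxy)-1-(3,4,5-trimethoxyphenyl)tetralin, via diarylcarbenium ion 15 (not isolated), via silyl trifluoroacetate 16 (not isolated)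
Conditions: CF3CO2H (10 equiv), CH2Cl2 (0.005 M), −40 → 0 °C; concentrate; then Bu4NF (5 equiv), THF, rt
Reagents that add atoms: none
Why: Directed (intramolecular) ionic hydrogenation, in which acid ionises the doubly benzylic tertiary alcohol to cation 15 and the Si–H of the C2 arm (six-membered transition state; the C3 arm is on the same face) transfers hydride to C1, so hydrogen enters cis to the two CH2O groups and the aryl group ends trans (1S), high dilution suppressing intermolecular transfer and fluoride then removing the silicon residues.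

**Step 9**
Reactants: 17
Product: 18 [(1S,2R,3S)-7,8-dihydroxy-6-methoxy-1-(3,4,5-trimethoxyphenyl)-1,2,3,4-tetrahydronaphthalene-2,3-diyl]dimethanol (target)
Conditions: H2 (1 atm), 10% Pd/C, EtOAc–MeOH, rt
Reagents that add atoms: none
Why: Catalytic hydrogenolysis cleaves the two benzylic C–O bonds of the diphenylmethylene ketal, while the aryl methyl ethers, the alcohols and the diaryl methine are inert and no stereocentre is touched.

**Compound list**
1 | 3,4,5-trimethoxytoluene | Cc1cc(OC)c(OC)c(OC)c1 | starting material
2 | 3,4,5-trimethoxybenzoyl chloride | COc1cc(cc(OC)c1OC)C(Cl)=O | starting material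
3 | (2,3,4-trimethoxy-6-methylphenyl)(3,4,5-trimethoxyphenyl)methanone | Cc1cc(OC)c(OC)c(OC)c1C(=O)c1cc(OC)c(OC)c(OC)c1 | intermediate
4 | (2,3-dihydroxy-4-methoxy-6-methylphenyl)(3,4,5-trimethoxyphenyl)methanone | Cc1cc(OC)c(O)c(O)c1C(=O)c1cc(OC)c(OC)c(OC)c1 | intermediate
5 | dichlorodiphenylmethane | ClC(Cl)(c1ccccc1)c1ccccc1 | starting material
6 | (7-methoxy-5-methyl-2,2-diphenyl-1,3-benzodioxol-4-yl)(3,4,5-trimethoxyphenyl)methanone | Cc1cc(OC)c2OC(c3ccccc3)(c3ccccc3)Oc2c1C(=O)c1cc(OC)c(OC)c(OC)c1 | intermediate
7 | 5-hydroxy-2(5H)-furanone (racemic) | OC1OC(=O)C=C1 | starting material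
8 | (+)-menthol, (1S,2R,5S) | C[C@H]1CC[C@@H]([C@H](C1)O)C(C)C | starting material
9 | (5S)-5-[(1S,2R,5S)-menthyloxy]-2(5H)-furanone | C[C@H]1CC[C@@H]([C@H](C1)O[C@@H]1C=CC(=O)O1)C(C)C | intermediate
10 | photodienol of 6 (hydroxy-o-quinodimethane: exocyclic C4=CH2 and C8a=C1(OH)Ar on dearomatised ring A, OH syn to the dioxole oxygen) | O/C(c1cc(OC)c(OC)c(OC)c1)=C1\C2=C(C(OC)=CC1=C)OC(c1ccccc1)(c1ccccc1)O2 | intermediate (not isolated)
11 | hydroxy lactone adduct (tetralin numbering 1R,2S,3S; C1 OH and aryl; γ-lactone C2–C(=O)–O–CH(O-menthyl)–C3 cis-fused, acetal carbon S with O-menthyl trans to the ring-B bonds; 6-OMe; 7,8-O2CPh2) | COc1cc2c(c3OC(c4ccccc4)(c4ccccc4)Oc13)[C@](O)(c5cc(OC)c(OC)c(OC)c5)[C@H]6C(=O)O[C@H](O[C@H]7C[C@@H](C)CC[C@@H]7C(C)C)[C@H]6C2 | intermediate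
12 | (1R,2R,3S)-1-hydroxy-2,3-bis(hydroxymethyl)-6-methoxy-7,8-(diphenylmethylenedioxy)-1-(3,4,5-trimethoxyphenyl)tetralin | COc1cc2c(c3OC(c4ccccc4)(c4ccccc4)Oc13)[C@](O)(c5cc(OC)c(OC)c(OC)c5)[C@@H](CO)[C@@H](CO)C2 | intermediate
13 | di-tert-butylchlorosilane | CC(C)(C)[SiH](Cl)C(C)(C)C | starting material
14 | bis(di-tert-butylsilyl) ether of 12 (both CH2O–SiH(t-Bu)2; C1–OH free) | COc1cc2c(c3OC(c4ccccc4)(c4ccccc4)Oc13)[C@](O)(c5cc(OC)c(OC)c(OC)c5)[C@@H](CO[SiH](C(C)(C)C)C(C)(C)C)[C@@H](CO[SiH](C(C)(C)C)C(C)(C)C)C2 | intermediate
15 | C1 diarylcarbenium trifluoroacetate derived from 14 | COc1cc2c(c3OC(c4ccccc4)(c4ccccc4)Oc13)[C+](c5cc(OC)c(OC)c(OC)c5)[C@@H](CO[SiH](C(C)(C)C)C(C)(C)C)[C@@H](CO[SiH](C(C)(C)C)C(C)(C)C)C2.[O-]C(=O)C(F)(F)F | intermediate (not isolated)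
16 | (1S,2R,3S) C1–H compound with the C2 arm as CH2O–Si(t-Bu)2–OCOCF3 and the C3 arm as CH2O–SiH(t-Bu)2 | COc1cc2c(c3OC(c4ccccc4)(c4ccccc4)Oc13)[C@H](c5cc(OC)c(OC)c(OC)c5)[C@@H](CO[Si](OC(=O)C(F)(F)F)(C(C)(C)C)C(C)(C)C)[C@@H](CO[SiH](C(C)(C)C)C(C)(C)C)C2 | intermediate (not isolated)
17 | (1S,2R,3S)-2,3-bis(hydroxymethyl)-6-methoxy-7,8-(diphenylmethylenedioxy)-1-(3,4,5-trimethoxyphenyl)tetralin | COc1cc2c(c3OC(c4ccccc4)(c4ccccc4)Oc13)[C@H](c5cc(OC)c(OC)c(OC)c5)[C@@H](CO)[C@@H](CO)C2 | intermediate
18 | [(1S,2R,3S)-7,8-dihydroxy-6-methoxy-1-(3,4,5-trimethoxyphenyl)-1,2,3,4-tetrahydronaphthalene-2,3-diyl]dimethanol | COc1cc2c(c(O)c1O)[C@H](c1cc(OC)c(OC)c(OC)c1)[C@@H](CO)[C@@H](CO)C2 | target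

**Step count**
Total steps: 9. Longest linear sequence: 8 (steps 1, 2, 3, 5, 6, 7, 8, 9; step 4 is the side branch).

**Three steps most likely to fail**

Step 5 (key step). The excited ketone or the dienol may be consumed before it meets the butenolide: the dienol can close to the benzocyclobutenol, and the butenolide can decay by sensitisation. Regio- or face control may also erode under irradiation. Fallback: light and cycloaddition are separated. Ketone 6 is irradiated alone (365 nm, degassed benzene, rt) until it has closed to the racemic benzocyclobutenol F1. F1 is then heated in the dark with 9 (toluene, 100–110 °C). Conrotatory ring opening with the hydroxyl group rotating outward regenerates dienol 10 thermally, and the same Diels–Alder addition should deliver 11. The fallback sets out from 6 and comes back at 11.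

Step 8. The cation may lose a proton to the C1=C2 alkene, be captured by the C3 arm oxygen as a bridged ether, or take hydride from a second molecule on its open face. Each path erodes the C1 configuration. Fallback: the cationic route is replaced by heterogeneous hydrogenolysis. Triol 12 is treated with W-2 Raney nickel in ethanol at 50–78 °C. Raney nickel cleaves benzylic C–OH bonds with retention, and the three hydroxyl groups on the same face should anchor that face to the metal, so hydrogen takes the place of the C1 oxygen. The fallback sets out from 12 and comes back at 17; should the ketal be cleaved as well, the product is 18 and step 9 falls away. It makes no new compound (F0).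

Step 2. Ether cleavage may stall after the first chelated methyl ether, or run on to the para methoxy group of the second ring under excess Lewis acid. Fallback: the second methyl ether is removed oxidatively. Ketone 3 is treated with BCl3 (1.1 equiv, CH2Cl2, −78 → 0 °C) to give the mono-phenol (2-hydroxy-3,4-dimethoxy-6-methylphenyl)(3,4,5-trimethoxyphenyl)methanone F2. Oxidative demethylation of this 2-methoxyphenol with IBX (DMF, rt) gives the ortho-quinone 3-methoxy-5-methyl-6-(3,4,5-trimethoxybenzoyl)cyclohexa-3,5-diene-1,2-dione F3. F3 is reduced without isolation by aqueous Na2S2O4 to catechol 4. The fallback sets out from 3 and comes back at 4.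

**Further compounds**
F1 | step 5 | racemic benzocyclobutenol valence isomer of 6 (C1–C4 bond closed; C1 carries OH and the 3,4,5-trimethoxyphenyl group) | COc1cc2c(c3OC(c4ccccc4)(c4ccccc4)Oc13)C(O)(c5cc(OC)c(OC)c(OC)c5)C2
F0 | step 8 | none | none
F2 | step 2 | (2-hydroxy-3,4-dimethoxy-6-methylphenyl)(3,4,5-trimethoxyphenyl)methanone | Cc1cc(OC)c(OC)c(O)c1C(=O)c1cc(OC)c(OC)c(OC)c1
F3 | step 2 | 3-methoxy-5-methyl-6-(3,4,5-trimethoxybenzoyl)cyclohexa-3,5-diene-1,2-dione | CC1=C(C(=O)c2cc(OC)c(OC)c(OC)c2)C(=O)C(=O)C(OC)=C1
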